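**Plan**

- Retrosynthesis: the C4–C8 bond between units 2 and 3 is cut first (a [2+2] Friedel–Crafts union of two dimers). In the lower dimer, ring C of unit 3 is opened at C4–C4a (cation–arene ring closure), then at the O1–C2 aryl ether (phenol + epoxide), then at the C4(unit 3)–C8(unit 4) bond (aryllithium + aldehyde). In the upper dimer the C4–C8 bond between units 1 and 2 is cut.
- Forward: units 1, 2 and 4 come from (+)-catechin. Unit 3 is built de novo from 3,5-bis(benzyloxy)phenol (ring A), a cinnamaldehyde-derived epoxy aldehyde (ring B and C2–C4) and C8-lithiated unit 4, and its pyran ring C is the last ring to arise, inside the lower dimer. The two dimers are then joined and all benzyl groups and one bromine cap are removed by hydrogenolysis.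
- Enabling feature: C4 of unit 3 is benzylic to ring A of unit 4 at C8, flanked by O1 and O7 and para to O5, so a cation there is a stabilised quinone-methide-type ion. C4a of unit 3 is a phloroglucinol-type carbon ortho to O1 and is held at six-ring distance through O1–C2–C3.
- Stereochemistry: C2/C3 of units 1, 2 and 4 come from the chiral pool. C3 of unit 3 comes from an enantioselective epoxidation and C2 from SN2 inversion of the same epoxide. The three C4 centres arise by 3,4-trans (4α) capture of C4 cations, in the ring closure through a chair transition state.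

Key step: step 8

Remark: the target is read as catechin-(4α→8)-catechin-(4α→8)-catechin-(4α→8)-catechin (every unit 2R,3S, every interflavan bond 3,4-trans). Flavan numbering is used for each unit, and the units are counted 1 to 4 from the upper end (free C8) to the terminal unit (C4H2).

**Route**

Step 1
Reactants: 1 (+)-catechin
Product: 2 tetra-O-benzylcatechin (benzyl ethers at O5, O7, O3′, O4′; 3-OH free)
Conditions: BnBr (4.4 equiv), K2CO3, DMF, 0 °C to rt
Reagents that add atoms: benzyl bromide, BrCc1ccccc1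
Why: Williamson etherification in which K2CO3 deprotonates only the four phenols, so the secondary 3-OH stays free and the chiral-pool centres C2 and C3 are untouched.

Step 2
Reactants: 2 tetra-O-benzylcatechin
Product: 3 8-bromo-tetra-O-benzylcatechin
Conditions: NBS (1.0 equiv), CH2Cl2, −78 to 0 °C
Reagents that add atoms: N-bromosuccinimide, O=C1CCC(=O)N1Br
Why: Electrophilic aromatic bromination, which in 5,7-di-O-benzyl flavan-3-ols should go to C8 in preference to C6 and gives both the handle for lithiation (unit 4) and the C8 cap (unit 1).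

Step 3
Reactants: 3 8-bromo-tetra-O-benzylcatechin
Product: 4 8-bromo-penta-O-benzylcatechin (additional benzyl ether at O3)
Conditions: NaH, BnBr, DMF, 0 °C to rt
Reagents that add atoms: benzyl bromide, BrCc1ccccc1
Why: Williamson etherification of the secondary alkoxide, which removes the acidic proton before lithiation and installs a group that falls in the final hydrogenolysis.

Step 4
Reactants: 5 3,4-bis(benzyloxy)benzaldehyde
Product: 6 (E)-3-[3,4-bis(benzyloxy)phenyl]prop-2-enal
Conditions: Ph3P=CHCHO (1.2 equiv), toluene, 90 °C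
Reagents that add atoms: (triphenylphosphoranylidene)acetaldehyde, O=CC=P(c1ccccc1)(c1ccccc1)c1ccccc1
Why: Wittig olefination with a stabilised formyl ylide, which should give the E-enal.

Step 5
Reactants: 6 (E)-3-[3,4-bis(benzyloxy)phenyl]prop-2-enal
Product: 7 (2R,3S)-3-[3,4-bis(benzyloxy)phenyl]oxirane-2-carbaldehyde (trans)
Conditions: (R)-2-{bis[3,5-bis(trifluoromethyl)phenyl](trimethylsilyloxy)methyl}pyrrolidine (10 mol %), 35% aq. H2O2, CH2Cl2, rt
Reagents that add atoms: hydrogen peroxide, OO
Why: Aminocatalytic nucleophilic epoxidation (iminium, then enamine) in which hydroperoxide should add to C-β of the E-iminium ion on the face left open by the silyloxydiarylmethyl group of the (R)-catalyst and the enamine closes the oxirane, so the trans-(2R,3S)-epoxide is expected; this fixes the later C3 (S) of unit 3 and, after inversion in step 7, its C2 (R).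

Step 6
Reactants: 4 8-bromo-penta-O-benzylcatechin; 7 (2R,3S)-3-[3,4-bis(benzyloxy)phenyl]oxirane-2-carbaldehyde
Product: 10 epoxy methyl ether (trans-oxirane of 7 carrying a methoxy(penta-O-benzylcatechin-8-yl)methyl group; both epimers at the methoxy carbon), via aryllithium 8 (not isolated), via lithium alkoxide 9 (not isolated)
Conditions: n-BuLi, THF, −78 °C; then 7, −78 °C; then MeOTf, −78 to −20 °C
Reagents that add atoms: methyl trifluoromethanesulfonate, COS(=O)(=O)C(F)(F)F
Why: Bromine–lithium exchange, 1,2-addition of the aryllithium to the aldehyde and O-methylation of the alkoxide in one flask, which makes the bond from C8 of unit 4 to the future C4 of unit 3 regiospecifically; the new carbinol centre need not be controlled because it is ionised in step 8.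

Step 7
Reactants: 10 epoxy methyl ether; 11 3,5-bis(benzyloxy)phenol
Product: 12 seco-dimer aryl ether, (1R,2S)-1-[3,4-bis(benzyloxy)phenyl]-1-[3,5-bis(benzyloxy)phenoxy]-3-methoxy-3-(penta-O-benzylcatechin-8-yl)propan-2-ol (both epimers at C3 of the chain)
Conditions: 11 (2 equiv), Cs2CO3 (0.2 equiv), DMF, 80 °C
Reagents that add atoms: none
Why: Base-catalysed SN2 opening of the trans-epoxide by the phenoxide at the benzylic carbon (the other epoxide carbon is hindered and inductively deactivated by the neighbouring methoxy-bearing centre), as in phenoxide openings of trans-3-arylglycidols; inversion should set C2 (R) and the erythro ether–alcohol relation that becomes 2,3-trans.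

Step 8
Reactants: 12 seco-dimer aryl ether
Product: 13 lower dimer, tetra-O-benzylcatechin-(4α→8)-penta-O-benzylcatechin (3-OH of the upper unit free)
Conditions: TMSOTf (0.2 equiv), 4 Å MS, CH2Cl2 (0.005 M), −78 to −30 °C; Et3N quench
Reagents that add atoms: none
Why: TMSOTf should ionise the benzylic methyl ether of either epimer of 12 to one cation at the future C4 of unit 3, stabilised as a quinone-methide-type ion by O1, O7 and O5 of ring A of unit 4, and a carbon ortho to the ether oxygen of the 3,5-bis(benzyloxy)phenoxy ring attacks it in an intramolecular Friedel–Crafts alkylation. The closest known reaction types are the acid-mediated epoxy-arene and benzylic-cation cyclisations of aryl 3-arylpropyl ethers to trans-4-arylchroman-3-ols and the Lewis-acid coupling of 4-alkoxyflavans with phloroglucinol-type arenes. Pyran ring C closes in the 6-exo-trig mode with respect to the exocyclic cationic C4=C8 unit (6-endo as seen from the arene C4a–C8a bond). C4 is set by a chair-like transition state in which C3–H lies in the cation plane to avoid allylic 1,3-strain with the ortho substituents of ring A of unit 4 and the tethered arene adds anti to the C3 oxygen, so that the 2-aryl, 3-hydroxy and 4-aryl groups all end up equatorial (2,3-trans-3,4-trans, 4α); C2 and C3 are carried in from 12. Ionisation at C4 and not at the C2 benzylic aryl ether rests on the far greater stabilisation by the trioxygenated ring, the two ortho positions of the phenoxy ring are equivalent and the para position cannot reach, so only one regioisomer can form, and high dilution suppresses intermolecular alkylation.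

Step 9
Reactants: 3 8-bromo-tetra-O-benzylcatechin
Product: 14 capped electrophile, (2R,3S,4S)-8-bromo-4-(2-ethoxyethoxy)-tetra-O-benzylcatechin
Conditions: DDQ (2 equiv), 2-ethoxyethanol (5 equiv), CH2Cl2, rt
Reagents that add atoms: 2-ethoxyethanol, CCOCCO
Why: Benzylic oxidation by hydride abstraction at C4 with DDQ and capture of the flavan-4-yl cation by the alcohol, the usual entry to C4-activated flavan-3-ols; the alkoxy group is expected cis to the 3-OH (4β), which is of no consequence because the centre is ionised again.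

Step 10
Reactants: 14 capped electrophile; 2 tetra-O-benzylcatechin
Product: 15 upper dimer, 8-bromo-tetra-O-benzylcatechin-(4α→8)-tetra-O-benzylcatechin
Conditions: 2 (2 equiv), TMSOTf (0.1 equiv), CH2Cl2, −78 °C; Et3N quench
Reagents that add atoms: none
Why: Lewis-acid Friedel–Crafts coupling of a flavan-4-yl cation with C8 of a 5,7-di-O-benzyl flavan, in which attack anti to the C3 oxygen should give the 3,4-trans (4α) bond; the bromine at C8 of the electrophile prevents its self-condensation.

Step 11
Reactants: 15 upper dimer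
Product: 16 dimeric electrophile (15 with a 4β-(2-ethoxyethoxy) group on its lower unit)
Conditions: DDQ (2 equiv), 2-ethoxyethanol (5 equiv), CH2Cl2, rt
Reagents that add atoms: 2-ethoxyethanol, CCOCCO
Why: DDQ hydride abstraction at the only benzylic CH2 (C4 of the lower unit, whose ring A is the more electron-rich); the diarylmethine C4–H of the upper unit is hindered and its ring carries the bromine, so it should be left.

Step 12
Reactants: 16 dimeric electrophile; 13 lower dimer
Product: 17 protected tetramer, 8-bromo-tetra-O-benzylcatechin-(4α→8)-tetra-O-benzylcatechin-(4α→8)-tetra-O-benzylcatechin-(4α→8)-penta-O-benzylcatechin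
Conditions: 13 (1.5 equiv), TMSOTf (0.3 equiv), CH2Cl2, −78 to −40 °C; Et3N quench
Reagents that add atoms: none
Why: The same Friedel–Crafts interflavan coupling in [2+2] form, in which the cation from 16 should be taken up anti to its C3 oxygen (4α) by C8 of the upper unit of 13, the most nucleophilic free position (ortho to O1, para to O5); 16 cannot self-condense at C8 because that position is brominated in unit 1 and substituted in unit 2.

Step 13
Reactants: 17 protected tetramer
Product: 18 catechin-(4α→8)-catechin-(4α→8)-catechin-(4α→8)-catechin (target)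
Conditions: H2 (1 atm), Pd(OH)2 on carbon, Et3N (1.1 equiv), THF/MeOH/H2O, rt
Reagents that add atoms: none
Why: Hydrogenolysis should remove the seventeen benzyl ethers and the aryl bromide in one operation, with Et3N taking up HBr to protect the acid-labile interflavan bonds; no stereocentre is affected.

**Compound list**

1 | (+)-catechin | Oc1cc(O)c2c(c1)O[C@H](c1ccc(O)c(O)c1)[C@@H](O)C2 | starting material
2 | tetra-O-benzylcatechin | c1(OCc9ccccc9)cc(OCc9ccccc9)c2c(c1)O[C@H](c3ccc(OCc9ccccc9)c(OCc9ccccc9)c3)[C@@H](O)C2 | intermediate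
3 | 8-bromo-tetra-O-benzylcatechin | c1(OCc9ccccc9)cc(OCc9ccccc9)c2c(c1Br)O[C@H](c3ccc(OCc9ccccc9)c(OCc9ccccc9)c3)[C@@H](O)C2 | intermediate
4 | 8-bromo-penta-O-benzylcatechin | c1(OCc9ccccc9)cc(OCc9ccccc9)c2c(c1Br)O[C@H](c3ccc(OCc9ccccc9)c(OCc9ccccc9)c3)[C@@H](OCc9ccccc9)C2 | intermediate
5 | 3,4-bis(benzyloxy)benzaldehyde | O=Cc1ccc(OCc2ccccc2)c(OCc2ccccc2)c1 | starting material
6 | (E)-3-[3,4-bis(benzyloxy)phenyl]prop-2-enal | O=C/C=C/c1ccc(OCc2ccccc2)c(OCc2ccccc2)c1 | intermediate
7 | (2R,3S)-3-[3,4-bis(benzyloxy)phenyl]oxirane-2-carbaldehyde | O=C[C@@H]1O[C@H]1c1ccc(OCc2ccccc2)c(OCc2ccccc2)c1 | intermediate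
8 | aryllithium (penta-O-benzylcatechin lithiated at C8) | [Li]c1c(OCc9ccccc9)cc(OCc9ccccc9)c2c1O[C@H](c3ccc(OCc9ccccc9)c(OCc9ccccc9)c3)[C@@H](OCc9ccccc9)C2 | intermediate
9 | lithium alkoxide (adduct of 8 to the aldehyde of 7; both carbinol epimers) | [Li]OC([C@@H]1O[C@H]1c3ccc(OCc9ccccc9)c(OCc9ccccc9)c3)c1c(OCc9ccccc9)cc(OCc9ccccc9)c2c1O[C@H](c3ccc(OCc9ccccc9)c(OCc9ccccc9)c3)[C@@H](OCc9ccccc9)C2 | intermediate
10 | epoxy methyl ether (oxirane configuration as in 7; both epimers at the methoxy carbon) | COC([C@@H]1O[C@H]1c3ccc(OCc9ccccc9)c(OCc9ccccc9)c3)c1c(OCc9ccccc9)cc(OCc9ccccc9)c2c1O[C@H](c3ccc(OCc9ccccc9)c(OCc9ccccc9)c3)[C@@H](OCc9ccccc9)C2 | intermediate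
11 | 3,5-bis(benzyloxy)phenol | Oc1cc(OCc2ccccc2)cc(OCc2ccccc2)c1 | starting material
12 | seco-dimer aryl ether, (1R,2S), both epimers at the methoxy carbon | c1(OCc9ccccc9)cc(OCc9ccccc9)cc(c1)O[C@H](c3ccc(OCc9ccccc9)c(OCc9ccccc9)c3)[C@@H](O)C(OC)c1c(OCc9ccccc9)cc(OCc9ccccc9)c2c1O[C@H](c3ccc(OCc9ccccc9)c(OCc9ccccc9)c3)[C@@H](OCc9ccccc9)C2 | intermediate
13 | lower dimer, tetra-O-benzylcatechin-(4α→8)-penta-O-benzylcatechin | c1(OCc9ccccc9)cc(OCc9ccccc9)c2c(c1)O[C@H](c3ccc(OCc9ccccc9)c(OCc9ccccc9)c3)[C@@H](O)[C@@H]2c1c(OCc9ccccc9)cc(OCc9ccccc9)c2c1O[C@H](c3ccc(OCc9ccccc9)c(OCc9ccccc9)c3)[C@@H](OCc9ccccc9)C2 | intermediate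
14 | capped electrophile, (2R,3S,4S)-8-bromo-4-(2-ethoxyethoxy)-tetra-O-benzylcatechin | c1(OCc9ccccc9)cc(OCc9ccccc9)c2c(c1Br)O[C@H](c3ccc(OCc9ccccc9)c(OCc9ccccc9)c3)[C@@H](O)[C@H]2OCCOCC | intermediate
15 | upper dimer, 8-bromo-tetra-O-benzylcatechin-(4α→8)-tetra-O-benzylcatechin | c1(OCc9ccccc9)cc(OCc9ccccc9)c2c(c1Br)O[C@H](c3ccc(OCc9ccccc9)c(OCc9ccccc9)c3)[C@@H](O)[C@@H]2c1c(OCc9ccccc9)cc(OCc9ccccc9)c2c1O[C@H](c3ccc(OCc9ccccc9)c(OCc9ccccc9)c3)[C@@H](O)C2 | intermediate
16 | dimeric electrophile (15 with 4β-(2-ethoxyethoxy) on the lower unit) | c1(OCc9ccccc9)cc(OCc9ccccc9)c2c(c1Br)O[C@H](c3ccc(OCc9ccccc9)c(OCc9ccccc9)c3)[C@@H](O)[C@@H]2c1c(OCc9ccccc9)cc(OCc9ccccc9)c2c1O[C@H](c3ccc(OCc9ccccc9)c(OCc9ccccc9)c3)[C@@H](O)[C@H]2OCCOCC | intermediate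
17 | protected tetramer | c1(OCc9ccccc9)cc(OCc9ccccc9)c2c(c1Br)O[C@H](c3ccc(OCc9ccccc9)c(OCc9ccccc9)c3)[C@@H](O)[C@@H]2c1c(OCc9ccccc9)cc(OCc9ccccc9)c2c1O[C@H](c3ccc(OCc9ccccc9)c(OCc9ccccc9)c3)[C@@H](O)[C@@H]2c1c(OCc9ccccc9)cc(OCc9ccccc9)c2c1O[C@H](c3ccc(OCc9ccccc9)c(OCc9ccccc9)c3)[C@@H](O)[C@@H]2c1c(OCc9ccccc9)cc(OCc9ccccc9)c2c1O[C@H](c3ccc(OCc9ccccc9)c(OCc9ccccc9)c3)[C@@H](OCc9ccccc9)C2 | intermediate
18 | catechin-(4α→8)-catechin-(4α→8)-catechin-(4α→8)-catechin | Oc1cc(O)c2c(c1)O[C@H](c1ccc(O)c(O)c1)[C@@H](O)[C@@H]2c1c(O)cc(O)c2c1O[C@H](c1ccc(O)c(O)c1)[C@@H](O)[C@@H]2c1c(O)cc(O)c2c1O[C@H](c1ccc(O)c(O)c1)[C@@H](O)[C@@H]2c1c(O)cc(O)c2c1O[C@H](c1ccc(O)c(O)c1)[C@@H](O)C2 | target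

**Step count and risks**

Total step count: 13.
Longest linear sequence: 8 steps from (+)-catechin (steps 1, 2, 3, 6, 7, 8, 12, 13).

Steps most likely to fail:

1. Step 12. The dimeric cation may be captured at C6 positions as well as at C8 of unit 3, the Lewis acid may cleave and scramble interflavan bonds already present, and the coupling may stall for steric reasons. The fallback builds the chain one unit at a time and sets out from 13. Compound 13 (in excess) is condensed under TMSOTf at −78 °C with the uncapped monomeric electrophile (2R,3S,4S)-4-(2-ethoxyethoxy)-tetra-O-benzylcatechin F1 (made from 2 with DDQ and 2-ethoxyethanol) to give the trimer tetra-O-benzylcatechin-(4α→8)-tetra-O-benzylcatechin-(4α→8)-penta-O-benzylcatechin F3. F3 is then condensed with the capped electrophile 14 under the same conditions, which returns to the route at 17. This sequence also dispenses with the dimeric electrophile 16 and therefore with steps 10 and 11.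

2. Step 8. Ionisation may occur at the C2 benzylic aryl ether instead of C4, the C4 cation may lose a proton or undergo a 1,2-hydride shift from C3 to a ketone, intermolecular alkylation may compete, or facial control in the ring closure may be poor. The fallback forms the same dimer by the classical intermolecular route and sets out from 2. One portion of 2 is oxidised with DDQ in the presence of 2-ethoxyethanol to (2R,3S,4S)-4-(2-ethoxyethoxy)-tetra-O-benzylcatechin F1. A second portion is benzylated at O3 (NaH, BnBr) to penta-O-benzylcatechin F2. F1 is then condensed with an excess of F2 under TMSOTf at −78 °C (4α-selective attack of C8 of F2 on the flavan-4-yl cation), which returns to the route at 13.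

3. Step 5. Iminium formation from the electron-rich enal may be slow, the p-alkoxyaryl epoxide may be opened by water or peroxide, and enantioselectivity may erode. The fallback uses metal-catalysed epoxidation of the allylic alcohol and sets out from 5. Horner–Wadsworth–Emmons reaction of 5 with triethyl phosphonoacetate (NaH, THF) gives ethyl (E)-3-[3,4-bis(benzyloxy)phenyl]prop-2-enoate F4. DIBAL-H (CH2Cl2, −78 °C) gives (E)-3-[3,4-bis(benzyloxy)phenyl]prop-2-en-1-ol F5. Sharpless asymmetric epoxidation (Ti(OiPr)4, L-(+)-diethyl tartrate, t-BuOOH, 4 Å MS, CH2Cl2, −20 °C) should give (2S,3S)-{3-[3,4-bis(benzyloxy)phenyl]oxiran-2-yl}methanol F6. Parikh–Doering oxidation (SO3·pyridine, DMSO, Et3N) then returns to the route at 7; only the C2 descriptor changes, not the geometry.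

Further compounds
F1 | step 8 | (2R,3S,4S)-4-(2-ethoxyethoxy)-tetra-O-benzylcatechin | c1(OCc9ccccc9)cc(OCc9ccccc9)c2c(c1)O[C@H](c3ccc(OCc9ccccc9)c(OCc9ccccc9)c3)[C@@H](O)[C@H]2OCCOCC
F2 | step 8 | penta-O-benzylcatechin | c1(OCc9ccccc9)cc(OCc9ccccc9)c2c(c1)O[C@H](c3ccc(OCc9ccccc9)c(OCc9ccccc9)c3)[C@@H](OCc9ccccc9)C2
F3 | step 12 | tetra-O-benzylcatechin-(4α→8)-tetra-O-benzylcatechin-(4α→8)-penta-O-benzylcatechin | c1(OCc9ccccc9)cc(OCc9ccccc9)c2c(c1)O[C@H](c3ccc(OCc9ccccc9)c(OCc9ccccc9)c3)[C@@H](O)[C@@H]2c1c(OCc9ccccc9)cc(OCc9ccccc9)c2c1O[C@H](c3ccc(OCc9ccccc9)c(OCc9ccccc9)c3)[C@@H](O)[C@@H]2c1c(OCc9ccccc9)cc(OCc9ccccc9)c2c1O[C@H](c3ccc(OCc9ccccc9)c(OCc9ccccc9)c3)[C@@H](OCc9ccccc9)C2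
F4 | step 5 | ethyl (E)-3-[3,4-bis(benzyloxy)phenyl]prop-2-enoate | CCOC(=O)/C=C/c1ccc(OCc2ccccc2)c(OCc2ccccc2)c1
F5 | step 5 | (E)-3-[3,4-bis(benzyloxy)phenyl]prop-2-en-1-ol | OC/C=C/c1ccc(OCc2ccccc2)c(OCc2ccccc2)c1
F6 | step 5 | (2S,3S)-{3-[3,4-bis(benzyloxy)phenyl]oxiran-2-yl}methanol | OC[C@@H]1O[C@H]1c1ccc(OCc2ccccc2)c(OCc2ccccc2)c1
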